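All runs stem from a simulated flask with made-up constants; scatter was added.

A yield in percent cannot be carried from one charge of solid substrate to another here: at 55 °C and 96.0 h, dusk on 40 mM read 20%, but midnight on 88 mM read 10%.

| flask | solid substrate | partner A | partner B | temperature | remark | time |
|---|---|---|---|---|---|---|
| dusk | 40 mM | 1.5 equiv | 1.8 equiv | 55 °C | run made earlier |  |
| autumn | 56 mM | 1.5 equiv | 1.8 equiv | 70 °C | run made earlier |  |
| midnight | 88 mM | 1.5 equiv | 1.8 equiv | 55 °C | run made earlier |  |
| ash | 40 mM | 1.50 equiv | 1.80 equiv |  | everything together at the start at 30 °C, warmed to 70 °C at 40 h | 50 h |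
| maple | 40 mM | 1.50 equiv (fed, over 40 h) | 1.80 equiv | 70 °C | all else is in the flask from the start; the feed brings no volume worth counting | 50 h |
| alder | 40 mM | 1.50 equiv (fed, over 40 h) | 1.80 equiv |  | the addition at 30 °C, then warmed to 70 °C; the feed brings no volume worth counting | 50 h |
| cedar | 40 mM | 1.50 equiv | 1.80 equiv | 70 °C | everything together at the start | 50 h |

- dusk (time / h: product / %): 8.00: 0; 12.0: 0; 20.0: 3; 30.0: 4; 40.0: 9; 60.0: 14; 96.0: 20
- autumn (time / h: product / %): 8.00: 2; 15.0: 4; 20.0: 7; 30.0: 7; 40.0: 9; 48.0: 10
- midnight (time / h: product / %): 5.00: 0; 15.0: 2; 30.0: 6; 40.0: 4; 60.0: 8; 96.0: 10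

(readings scatter by 1.5 percentage points)

- given per volume of solution although it is solid: solid substrate
- at the start none of the solid substrate is in solution

- the flask with the highest amount of product, in percent of the solid substrate charged ("all alike" if they lie within 1.5 percentage points) (ash / maple / alder / cedar / all alike)
- final product, as a percentage of the solid substrate charged, in ash
- final product, as a percentage of the solid substrate charged, in maple
- final product, as a percentage of the solid substrate charged, in alder
- final product, as a percentage of the solid substrate charged, in cedar

I built the flask up in steps. First I took the main step alone, with product formed in proportion to the charge. That carries the percent unchanged, so it gave midnight 17.6 mM of product and gave cedar about autumn's 10%. But midnight read 8.80 mM against dusk's 8.00 mM.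

Second I added the solid, none of which is in solution at the start. In logarithms, the order in the charge, with partners scaled alongside, is the log of the product ratio over the log of the charge ratio. I read 0.121, under a scatter of 1.5 percentage points, so close to zero order. What carries at 55 °C, with the equivalents held, is then mM rather than percent, and I took the same to hold at 70 °C. Autumn at 70 °C gave the output rate r, 0.117 mM h⁻¹, the product in mM per hour averaged over that run. With t the time and c the charge, the percent is r t / c, which put cedar at 14.6%.

Third I added the rest. No run fed partner A, so I kept maple at cedar's figure. Ash and alder have 10.0 h hot after the cold hours. Autumn's early rate, read as 0.196 mM h⁻¹, over those hours gave a low estimate of 4.90%, counting nothing from the cold, and I placed both flasks between that estimate and cedar.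

The forecast, unlike my level pair, put maple first with 17% over cedar's 14%, and 8% for ash and 8% for alder, saying of maple “it should do slightly better, though this is uncertain”.

The flasks gave 9.70% in ash, 16.4% in maple, 10.3% in alder and 14.7% in cedar, so maple stood highest.

    starting material + partner B → open intermediate (k = 0.220 M⁻¹ min⁻¹, Ea = 62.0 kJ mol⁻¹)
    solid substrate ⇌ starting material, rate k2*(cs2 - [starting material]) while solid is left; crystals form when [starting material] > cs2 (solubility = 2.10 mM, k = 0.00130 min⁻¹)
    partner B + partner A → second intermediate (k = 0.0730 M⁻¹ min⁻¹, Ea = 62.0 kJ mol⁻¹)
    partner A ⇌ dormant form (K = 2.00, k = 0.00130 min⁻¹, Ea = 116 kJ mol⁻¹, ΔH = −14.0 kJ mol⁻¹)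
    open intermediate + second intermediate → product (k = 0.520 M⁻¹ min⁻¹, Ea = 85.0 kJ mol⁻¹)
    (constants at 70 °C)

Cedar's 14.7% stood beside the reckoned 14.6%, ash and alder lay inside their bracket, and maple lay 1.8 points above r t / c. For a neighbour of maple charged with 24 mM, equivalents and time held, the same r gave a reckoned 24.3%. That flask gave 24.6%, which is 5.90 mM of product against maple's 6.57 mM.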